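| flask | Z | G | temperature | remark | time |
|---|---|---|---|---|---|
| winter | 0.55 M | 1.98 M | −45 °C | run made earlier |  |
| dusk | 2.2 M | 1.98 M | −20 °C | run made earlier |  |
| birch | 1.1 M | 1.98 M |  | at 0 °C until 6.0 h, from then on at −40 °C | 12 h |
| cedar | 1.1 M | 1.98 M | 0 °C |  | 12 h |
| maple | 1.1 M | 1.98 M | −20 °C |  | 12 h |
| elm | 1.1 M | 1.98 M | −40 °C |  | 12 h |

| run | time / h | X / % | Z / % |
|---|---|---|---|
| winter | 10.0 | 7.7 | 93.8 |
| winter | 30.0 | 18.3 | 81.0 |
| winter | 60.0 | 34.1 | 65.2 |
| winter | 72.0 | 39.0 | 59.8 |
| winter | 120 | 58.2 | 40.4 |
| dusk | 6.00 | 45.9 | 47.7 |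
| dusk | 15.0 | 41.8 | 25.1 |
| dusk | 20.0 | 34.2 | 24.5 |
| dusk | 25.0 | 25.9 | 22.4 |
| dusk | 30.0 | 23.7 | 22.3 |

(each reading ± 1 percentage point)

- the flask that comes out highest in amount of X, in percent of the Z charged, or "all alike" when all lie within 1.5 percentage points (birch / cedar / maple / elm / all alike)
- X at the end, in percent of the Z charged, birch
- X at the end, in percent of the Z charged, cedar
- X at the end, in percent of the Z charged, maple
- X at the end, in percent of the Z charged, elm

- Percent of the Z charged is the unit that turns a closed flask into a balance: Z, X and anything unseen add up to 100, so what Z and X do not account for is held by something unmeasured.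
- In dusk, at −20 °C, this missing share grows from 6.40% at 6.00 h to 54.0% at 30.0 h. From 15.0 h onward, X falls from 41.8% to 23.7% while Z moves from 25.1% to 22.3%, so the readings point to X as the source of the missing share.
- Take this loss as a first-order consecutive step, with a rate proportional to [X]. The gain in the missing share then equals a constant times the X-hours, the area under the X curve, which counts the hours the whole charge would have had to stand as X. Trapezoids through the dusk readings give 8.59 h.
- The leak constant, the fraction of X lost per hour, is that gain divided by the X-hours, read here as 0.0554 h⁻¹.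
- Maple runs at the same −20 °C, so the leak constant carries over to it. This reckoning also assumes that Z in maple falls first order, as it nearly does in winter, with the constant from the first dusk reading, 0.123 h⁻¹. That constant is a rough transfer, since dusk was charged with twice the Z of maple.
- Z then disappears faster than X leaks, and the two consecutive steps give this reckoning 52.1% of X in maple at 12 h.
- The forecast names maple as highest, with X at 11% in birch, 6% in cedar, 60% in maple and 16% in elm. For maple, its grounds are “about 80% formed, about 20% lost”, and its 60% stands above the 52.1% reckoned here.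
- The flasks give 5.87% in birch, 5.56% in cedar, 63.3% in maple and 11.8% in elm. Maple comes out highest, and the forecast for birch stands 5.1 percentage points above what that flask gives.

    Z + G → X, rate k1*[Z]^0.5*[G]^0.5 (k = 5.40 × 10⁻⁴ s⁻¹, Ea = 73.0 kJ mol⁻¹)
    G ⇌ E (K = 1.60, k = 3.20 × 10⁻⁴ s⁻¹, Ea = 89.0 kJ mol⁻¹, ΔH = −18.0 kJ mol⁻¹)
    X ⇌ L (K = 17.0, k = 2.60 × 10⁻⁴ s⁻¹, Ea = 82.0 kJ mol⁻¹, ΔH = −21.0 kJ mol⁻¹)
    (constants at 0 °C)

- The reaction of X to L, both ways, is the main reason for the low X in cedar, which goes from 5.56% to 100% when that step is struck out. In maple, X stands at 61.5% at 6.00 h and 63.3% at 12.0 h, so trapezoids from zero at the start estimate the X-hours at 5.59 h, and the leak constant turns these into an estimate of 31.0% of L against the 33.4% in the flask. The neighbour of maple charged with 0.79 M of G ends with 39.0% of X; scaling the maple X-hours to that end value, which assumes an X curve of the same shape, gives a rough estimate of 19.1% of L, and that flask holds 21.1%.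

Readings and results come from a simulation with constants of no real substance; noise was put on by code.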